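The west readings could not tell me the order in starting material, because they stop at 71% of it left, where exponential and reciprocal decay, drawn through that last reading, differ at 3.00 min by 1.2 percentage points, less than the scatter of a reading.

- west: starting material 0.30 M; reagent 1.8 equiv; run made earlier
- flask: starting material 0.20 M; reagent 1.80 equiv; time 80 min

- west (time / min: starting material / %, single product / %): 0.667: 100, 1; 1.33: 91, 3; 3.00: 85, 4; 8.00: 71, 16

(standard deviation of a reading: 2 percentage points)



1. how much starting material there is at 80 min, in percent of the starting material charged
2. how much single product there is at 80 min, in percent of the starting material charged
3. how much bis adduct there is at 80 min, in percent of the starting material charged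
4. how much triple product there is at 80 min, in percent of the starting material charged

At 3.00 min the west run read 15.0% of the starting material gone but 4% single product, less than the loss, which left open a second step drawing on the starting material directly. If the reagent's concentration stands in the rate, the decay is pseudo-first-order and the fraction left falls exponentially. If the starting material's own concentration stands there, the reciprocal of that fraction rises linearly. Assuming bimolecular steps and held equivalents, both laws run on one variable, the charge-time, starting concentration multiplied by time, which was 2.40 M·min at the last west reading.

So I decided to hold 1.80 equiv of reagent, lower the concentration to 0.20 M and run for 80 min, a charge-time of 16.0 M·min, or 6.67 west runs. Raising the west reading of 71% to that power gave 10.2%, and the linear law gave 26.9%. Both limits carry that reading's scatter, but they lay 17 points apart, more than the scatter of a reading, so this flask could show the order. I committed to starting material between them.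

The forecast gave 31% starting material, above my upper limit, with 12% single product, 47% bis adduct and 10% triple product, reasoning that “each converted molecule uses about two equivalents”. The flask gave 21.4% starting material, 37.4% single product, 0.591% bis adduct and 0.197% triple product.

    starting material + reagent → single product (k = 1.96 M⁻¹ h⁻¹)
    reagent + single product → bis adduct (k = 0.0808 M⁻¹ h⁻¹)
    reagent + bis adduct → triple product (k = 1.98 M⁻¹ h⁻¹)
    2 starting material → self-condensation product (k = 3.01 M⁻¹ h⁻¹)

The starting material in this flask lay between my limits, and the scheme holds both kinds of loss: at the start, the addition of reagent used starting material at 0.59 of the rate of self-condensation. By 80 min, the flask held 40.5% self-condensation product and 78% of its reagent. I put the same reckoning on the neighbour charged with 0.80 M starting material, at the same equivalents and time. Its charge-time was 26.7 west runs, so the limits were 0.0108% and 8.41%. That neighbour held 2.03% starting material.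

All runs are simulated for an exercise; the scatter is artificial.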